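**Retrosynthetic overview**

- Target ⇒ retro-Claisen cleavage (C1–C9) and hemiketal (C3–O–C9) ⇒ transient 3-hydroxy type A bicyclo[3.3.1]nonane-2,4,9-trione ⇒ tertiary cation–enol closure (C1–C8) ⇒ monocyclic, C3-hydroxylated, dearomatized acylphloroglucinol; all three events run in one flask.
- Ring order: six-membered carbocycle (C1–C8) first, oxygen bridge C3–O–C9 second; C1–C9 cleavage then leaves the γ-lactone and the eight-membered ring.
- Monocycle ⇒ C3 enolate hydroxylation plus dearomative C5 alkylation of clusiaphenone B with an enantiopure C15 iodo alcohol.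
- C15 iodo alcohol ⇒ nerol (Sharpless epoxidation, copper-catalysed prenyl Grignard opening at C2, Appel iodination).
- Clusiaphenone B ⇒ 2,4,6-trihydroxybenzophenone + prenyl bromide.

Assumption: biogenetic locants are used for ring carbons (C1 = CH carrying benzoyl, C2 = ketone next to it, C3 = O-bearing quaternary carbon, C4 = bridging ketone, C5 = quaternary carbon next to lactone carbonyl C9, C6 = CH2, C7 = CH carrying prenyl, C8 = quaternary carbon carrying methyl and 4-methylpent-3-enyl); 2,4,6-trihydroxybenzophenone, nerol and prenylmagnesium chloride (C5H9MgCl, THF solution) are bought.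

**Route**

Step 1
Reactants: 1 2,4,6-trihydroxybenzophenone; 2 prenyl bromide (1-bromo-3-methylbut-2-ene)
Product: 3 clusiaphenone B, [2,4,6-trihydroxy-3,5-bis(3-methylbut-2-en-1-yl)phenyl](phenyl)methanone
Conditions: 2 (2.2 equiv), 10% aq. KOH, 0 °C
Reagents that add atoms: none
Why: The ambident phenoxide of the electron-rich acylphloroglucinol is C-alkylated by the allylic bromide at both free ring carbons in water (Friedel–Crafts-type C-prenylation), and no stereocenter is formed.

Step 2
Reactants: 4 nerol
Product: 5 [(2R,3S)-3-methyl-3-(4-methylpent-3-en-1-yl)oxiran-2-yl]methanol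
Conditions: Ti(OiPr)4 (10 mol%), D-(−)-diethyl tartrate (12 mol%), t-BuOOH, 4 Å molecular sieves, CH2Cl2, −20 °C
Reagents that add atoms: tert-butyl hydroperoxide, CC(C)(C)OO
Why: Sharpless asymmetric epoxidation of the Z-allylic alcohol with the D-tartrate catalyst gives the (2R,3S)-epoxide, which fixes the absolute configuration of the two carbons that become C7 and C8.

Step 3
Reactants: 5 [(2R,3S)-3-methyl-3-(4-methylpent-3-en-1-yl)oxiran-2-yl]methanol; 6 prenylmagnesium chloride
Product: 7 (2S,3S)-3,7-dimethyl-2-(3-methylbut-2-en-1-yl)oct-6-ene-1,3-diol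
Conditions: 6 (3.5 equiv), CuI (10 mol%), THF, −30 to 0 °C; aq. NH4Cl
Reagents that add atoms: none
Why: Copper-catalysed Grignard opening of the 2,3-epoxy alcohol is an SN2 reaction at the less substituted C2 with inversion, which sets C7, leaves the tertiary C–O bond (future C8) untouched, and couples the prenyl unit at its unsubstituted CH2 terminus.

Step 4
Reactants: 7 (2S,3S)-3,7-dimethyl-2-(3-methylbut-2-en-1-yl)oct-6-ene-1,3-diol
Product: 8 (2R,3S)-1-iodo-3,7-dimethyl-2-(3-methylbut-2-en-1-yl)oct-6-en-3-ol
Conditions: I2, PPh3, imidazole, CH2Cl2, 0 °C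
Reagents that add atoms: iodine, [I][I]
Why: Appel reaction, in which PPh3/I2 converts only the primary hydroxyl while the tertiary alcohol and both stereocenters are not involved (the descriptor at C2 changes only because CH2I outranks the carbinol carbon).

Step 5
Reactants: 3 clusiaphenone B; 8 (2R,3S)-1-iodo-3,7-dimethyl-2-(3-methylbut-2-en-1-yl)oct-6-en-3-ol
Product: 10 (4S,6S)-2-benzoyl-3,4-dihydroxy-6-[(2S,3S)-3-hydroxy-3,7-dimethyl-2-(3-methylbut-2-en-1-yl)oct-6-en-1-yl]-4,6-bis(3-methylbut-2-en-1-yl)cyclohex-2-ene-1,5-dione, via alkylated dienone 9 (not isolated)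
Conditions: LiN(SiMe3)2 (2.1 equiv), THF–toluene, −78 °C; 8, 0 to 40 °C; LiN(SiMe3)2 (2.2 equiv), −78 °C, then 2-(phenylsulfonyl)-3-phenyloxaziridine; AcOH, −78 °C; chromatography
Reagents that add atoms: 2-(phenylsulfonyl)-3-phenyloxaziridine, O=S(=O)(c1ccccc1)N1OC1c1ccccc1
Why: Alkylative dearomatization of the lithium dianion of 3 by the primary iodide at a prenyl-bearing ring carbon creates the quaternary C5 without control (both ring epimers form and the 6R dienone 9 is the one that leads on), after which Davis hydroxylation of the regenerated dienolate at its most nucleophilic carbon C3 (the laboratory counterpart of the deoxyhumulone-to-humulone oxidation) is expected to occur anti to the branched C15 chain, i.e. cis to the C5 prenyl group, and the unwanted ring diastereomer is removed by chromatography here.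

Step 6
Reactants: 10 (4S,6S)-2-benzoyl-3,4-dihydroxy-6-[(2S,3S)-3-hydroxy-3,7-dimethyl-2-(3-methylbut-2-en-1-yl)oct-6-en-1-yl]-4,6-bis(3-methylbut-2-en-1-yl)cyclohex-2-ene-1,5-dione
Product: 14 (1R,3S,4R,5R,7S)-5-benzoyl-4-methyl-1,3,7-tris(3-methylbut-2-en-1-yl)-4-(4-methylpent-3-en-1-yl)-8-oxabicyclo[5.2.1]decane-6,9,10-trione, via tertiary mesylate 11 (not isolated), via bicyclic hydroxytrione 12 (not isolated), via bridged hemiketal 13 (not isolated)
Conditions: MsCl (1.2 equiv), Et3N (4 equiv), CH2Cl2, −40 to 0 °C; then DBU (1 equiv), 23 °C; aq. NH4Cl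
Reagents that add atoms: none
Why: Proposed new method: mesylation of the unhindered tertiary C8 carbinol gives 11, which ionises above about −20 °C, and because C3 is already quaternary and C4 cannot enolise, the only carbon nucleophile within reach is C1 of the 2-benzoyl-1,3-dione enolate, which closes the six-membered ring through a chair with the C7 prenyl and C8 homoprenyl groups equatorial and attacks C8 anti to the leaving group (net inversion, so the nerol-derived configuration and the chair preference point to the same C8 epimer, and C1/C5 are necessarily cis-bridged), whereupon the C3 hydroxyl of 12, held syn to C9, adds to the bridging ketone and the hemiketal alkoxide of 13 expels C1 as a stabilised 1,3-diketonate (retro-Claisen), which drains the weakly favoured C–C closure irreversibly and, after thermodynamic protonation of the epimerisable C1, gives 14; the closest known reaction types are the mesylate-triggered tertiary-cation cyclisation of dearomatised acylphloroglucinols to type A cores, the C3–OH/C9 hemiketal formed when hyperforin is oxidised in air, and the retro-Claisen opening of non-enolisable 1,3-diketones.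

**Compound list**

1 | 2,4,6-trihydroxybenzophenone | O=C(c1ccccc1)c1c(O)cc(O)cc1O | starting material
2 | prenyl bromide (1-bromo-3-methylbut-2-ene) | CC(C)=CCBr | starting material
3 | clusiaphenone B, [2,4,6-trihydroxy-3,5-bis(3-methylbut-2-en-1-yl)phenyl](phenyl)methanone | O=C(c1ccccc1)c1c(O)c(CC=C(C)C)c(O)c(CC=C(C)C)c1O | intermediate
4 | nerol, (2Z)-3,7-dimethylocta-2,6-dien-1-ol | CC(C)=CCC/C(C)=C\CO | starting material
5 | [(2R,3S)-3-methyl-3-(4-methylpent-3-en-1-yl)oxiran-2-yl]methanol | CC(C)=CCC[C@]1(C)O[C@@H]1CO | intermediate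
6 | prenylmagnesium chloride (3-methylbut-2-en-1-ylmagnesium chloride) | CC(C)=CC[Mg]Cl | starting material
7 | (2S,3S)-3,7-dimethyl-2-(3-methylbut-2-en-1-yl)oct-6-ene-1,3-diol | CC(C)=CCC[C@@](O)(C)[C@@H](CC=C(C)C)CO | intermediate
8 | (2R,3S)-1-iodo-3,7-dimethyl-2-(3-methylbut-2-en-1-yl)oct-6-en-3-ol | CC(C)=CCC[C@@](O)(C)[C@@H](CC=C(C)C)CI | intermediate
9 | (6R)-2-benzoyl-3,5-dihydroxy-6-[(2S,3S)-3-hydroxy-3,7-dimethyl-2-(3-methylbut-2-en-1-yl)oct-6-en-1-yl]-4,6-bis(3-methylbut-2-en-1-yl)cyclohexa-2,4-dien-1-one | O=C1C(C(=O)c2ccccc2)=C(O)C(CC=C(C)C)=C(O)[C@@]1(CC=C(C)C)C[C@H](CC=C(C)C)[C@@](C)(O)CCC=C(C)C | intermediate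
10 | (4S,6S)-2-benzoyl-3,4-dihydroxy-6-[(2S,3S)-3-hydroxy-3,7-dimethyl-2-(3-methylbut-2-en-1-yl)oct-6-en-1-yl]-4,6-bis(3-methylbut-2-en-1-yl)cyclohex-2-ene-1,5-dione (4-OH cis to the 6-prenyl group) | O=C1C(C(=O)c2ccccc2)=C(O)[C@@](O)(CC=C(C)C)C(=O)[C@@]1(CC=C(C)C)C[C@H](CC=C(C)C)[C@@](C)(O)CCC=C(C)C | intermediate
11 | tertiary methanesulfonate of 10 at the side-chain C3 carbinol (same configuration at all centers) | O=C1C(C(=O)c2ccccc2)=C(O)[C@@](O)(CC=C(C)C)C(=O)[C@@]1(CC=C(C)C)C[C@H](CC=C(C)C)[C@@](C)(OS(C)(=O)=O)CCC=C(C)C | intermediate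
12 | (1S,3R,5S,7S,8R)-1-benzoyl-3-hydroxy-8-methyl-3,5,7-tris(3-methylbut-2-en-1-yl)-8-(4-methylpent-3-en-1-yl)bicyclo[3.3.1]nonane-2,4,9-trione | CC(C)=CCC[C@]1(C)[C@@H](CC=C(C)C)C[C@@]2(CC=C(C)C)C(=O)[C@]1(C(=O)c1ccccc1)C(=O)[C@@](O)(CC=C(C)C)C2=O | intermediate
13 | C3–O–C9 hemiketal of 12 (9-hydroxy, oxygen bridge on the face anti to the C6–C8 bridge, other centers as in 12) | CC(C)=CCC[C@]1(C)[C@@H](CC=C(C)C)C[C@@]2(CC=C(C)C)[C@]3(O)O[C@](CC=C(C)C)(C2=O)C(=O)[C@]13C(=O)c1ccccc1 | intermediate
14 | (1R,3S,4R,5R,7S)-5-benzoyl-4-methyl-1,3,7-tris(3-methylbut-2-en-1-yl)-4-(4-methylpent-3-en-1-yl)-8-oxabicyclo[5.2.1]decane-6,9,10-trione (biogenetic locants 1R,3S,5R,7S,8R) | CC(C)=CCC[C@]1(C)[C@@H](CC=C(C)C)C[C@@]2(CC=C(C)C)C(=O)O[C@@](CC=C(C)C)(C(=O)[C@H]1C(=O)c1ccccc1)C2=O | target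

**Step count and risks**

Total step count: 6. Longest linear sequence: 5 (4 → 5 → 7 → 8 → 10 → 14).

Steps most likely to fail:

Step 6 (cascade). The cation can be captured by the enol oxygen (pyran) or lose a proton, the enolate may be sulfonylated, and only the diastereomer with C3–OH trans to the chain can lactonise. The fallback sets out from 9, obtained by quenching step 5 before the second base charge and the oxidant and purifying the 6R ring epimer. MsCl/Et3N in CH2Cl2 at −40 to 0 °C closes C1–C8 on this non-hydroxylated dienone through the same chair and gives the benzoyl analogue of hyperforin F1. KN(SiMe3)2 (1.1 equiv) in THF at −78 °C followed by the same oxaziridine hydroxylates the C2–C3–C4 enolate of F1 from the face syn to C9, the other face being blocked by the C6–C8 bridge. On warming to 0 °C the C3 alkoxide adds to C9 and the hemiketal alkoxide expels C1 as the 1,3-diketonate, so the sequence comes back to the route at 14. This puts the oxidation after the carbocyclisation, so C3 is fixed by the bicycle instead of by the chain; the price is that C3 of 9 is a second carbon nucleophile during ring closure.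

Step 5 (alkylation and hydroxylation). The β-branched iodide may react slowly or at oxygen, C5 is formed as both epimers so at most half of the material is usable, the facial selectivity at C3 rests only on shielding by the chain, and the α-ketol must be kept cold to avoid acyloin ring contraction. The fallback sets out from 1. One equivalent of 2 in 10% aq. KOH at 0 °C gives 3-prenyl-2,4,6-trihydroxybenzophenone F2. Its dianion (LiN(SiMe3)2, THF–toluene) is alkylated by 8 at the only free ring carbon, a rearomatising C-alkylation that does not have to build a quaternary center, and gives the fully substituted arene F3. Dearomative prenylation of F3 with the reactive allylic bromide 2 (10% aq. KOH, 0 °C) at the chain-bearing carbon then gives both ring epimers beside a separable gem-diprenyl regioisomer, and the sequence comes back to the route at 9, which is hydroxylated as in step 5.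

Step 3 (epoxide opening). The prenyl nucleophile may couple through its substituted terminus and some attack at C3 is possible. The fallback sets out from 5. Allylmagnesium bromide with CuI (10 mol%) in THF at −30 °C opens C2 with inversion and cannot give a branched isomer; it furnishes the allyl diol F4. Cross-metathesis of F4 with 2-methylbut-2-ene (neat, second-generation Grubbs catalyst, 5 mol%, 40 °C) converts the terminal vinyl group into the prenyl group, and the sequence comes back to the route at 7.

**Further compounds**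

F1 | step 6 | (1S,5R,7S,8R)-1-benzoyl-2-hydroxy-8-methyl-3,5,7-tris(3-methylbut-2-en-1-yl)-8-(4-methylpent-3-en-1-yl)bicyclo[3.3.1]non-2-ene-4,9-dione | CC(C)=CCC[C@]1(C)[C@@H](CC=C(C)C)C[C@@]2(CC=C(C)C)C(=O)[C@]1(C(=O)c1ccccc1)C(O)=C(CC=C(C)C)C2=O
F2 | step 5 | [2,4,6-trihydroxy-3-(3-methylbut-2-en-1-yl)phenyl](phenyl)methanone | O=C(c1ccccc1)c1c(O)cc(O)c(CC=C(C)C)c1O
F3 | step 5 | [2,4,6-trihydroxy-3-[(2S,3S)-3-hydroxy-3,7-dimethyl-2-(3-methylbut-2-en-1-yl)oct-6-en-1-yl]-5-(3-methylbut-2-en-1-yl)phenyl](phenyl)methanone | O=C(c1ccccc1)c1c(O)c(CC=C(C)C)c(O)c(C[C@H](CC=C(C)C)[C@@](C)(O)CCC=C(C)C)c1O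
F4 | step 3 | (2S,3S)-3,7-dimethyl-2-(prop-2-en-1-yl)oct-6-ene-1,3-diol | CC(C)=CCC[C@@](O)(C)[C@@H](CC=C)CO
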